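I had to commit the starting material to one of four ways of running the same reactions, so I wanted to know beforehand which way hands it the coupling partner.

in all of them: coupling partner 1.10 equiv; free catalyst 1 mol%

| flask | starting material | second substrate | time | remark |
|---|---|---|---|---|
| Wednesday's | 10 mM | 2.00 equiv | 4.0 d | everything together in a closed stirred flask, run for 4.0 d |
| Friday's | 10 mM (fed, over 2.00 d) | 2.00 equiv | 4.0 d | a stirred flask in which starting material is dosed at a steady rate over 2.00 d without added volume, worked up at 4.0 d |
| Monday's | 10 mM | 2.00 equiv (fed, over 2.00 d) | 4.0 d | all but second substrate at the start; second substrate goes in evenly over 2.00 d, the run ends at 4.0 d |
| Saturday's | 10 mM | 2.00 equiv |  | one stirred flow tank at steady state, fed with the mixture as stated, mean residence time 4.0 d |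

    second substrate + coupling partner + free catalyst → free catalyst + second product (k1 = 98.6 M⁻² s⁻¹)
    starting material + coupling partner + free catalyst → free catalyst + target (k2 = 70.8 M⁻² s⁻¹)
    free catalyst → spent catalyst (k3 = 3.66 × 10⁻⁹ s⁻¹)
    starting material + coupling partner → uncatalysed product (k4 = 4.59 × 10⁻⁴ M⁻¹ s⁻¹)

- the set-up with the highest amount of target at the outlet or at the end, in percent of the starting material put in ("none" if the first two lie within 2 percentage points) (Wednesday's / Friday's / Monday's / Saturday's / none)
- amount of target at the outlet or at the end, in percent of the starting material put in, Wednesday's
- amount of target at the outlet or at the end, in percent of the starting material put in, Friday's
- amount of target at the outlet or at the end, in percent of the starting material put in, Monday's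
- amount of target at the outlet or at the end, in percent of the starting material put in, Saturday's

- the stated concentrations are those of everything mixed, before any reaction; amounts are the same in each set-up
- the feed brings no volume worth counting
- run time (Wednesday's): 4.0 d

I began with the balance of the coupling partner, because its charge of 11.0 mM stood below the 30.0 mM of the two substrates together. It is the limiting reagent, and the yield is a question of how it is split. My first estimate of the split was the ratio of the two catalysed constants, 1.39, with the catalyst cancelling. But step 4 also takes partner, without catalyst: at 0.100 mM of free catalyst it runs at 6.48% of step 2, which I could not drop. Counting both routes of the starting material gave 1.31. I called this the selectivity factor: how much faster a unit of second substrate takes partner than a unit of starting material does. Of the starting material consumed, 93.9% becomes target.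

I then doubted that the factor stays constant, but step 3 removes about 0.126% of the catalyst in 4.0 d, so I kept it. In Wednesday's flask both substrates meet the same partner and catalyst, so the fraction of second substrate left is the fraction of starting material left raised to the factor. Trying 0.7 left, the partner taken came to 10.5 mM, short of the charge. One linear correction brought the starting material left to 68.4%, which gave 29.7% of target.

In Friday's flask the partner first meets second substrate with no starting material present, and its half-life against that substrate at the charged concentration is 0.0407 d, far shorter than the 2.00 d dose. So I expected little target. Monday's flask is the mirror, with a half-life at the charged concentration of 0.106 d against starting material, also shorter than the 2.00 d dose, so I expected much target. I did not integrate these two, so for them I had directions and no numbers, and I did not solve Saturday's tank.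

The forecast named Monday's as best, with 29.7% for Wednesday's, 3% for Friday's, 74% for Monday's and 30.1% for Saturday's. Its ground was that "Dosing the second substrate slowly lets the starting material take most of the partner".

The simulation gave 29.7% for Wednesday's, 2.38% for Friday's, 74.8% for Monday's and 30.0% for Saturday's, so the best was Monday's. Wednesday's flask ended with 68% of its starting material and 61% of its second substrate, and the first raised to the factor gives 60.3%. In the neighbour of Monday's flask with 2.5 mM of starting material, the same loading means 0.0250 mM of catalyst, so the factor becomes 1.11 and the share of consumed starting material going to target 79.4%. That neighbour ended with 39.5% of target and 10.3% of uncatalysed product.

All constants were chosen freely; what happens was integrated by code.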